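**Retrosynthetic overview**
1. Target 42 ⇐ 4-O-TES lactone 41 ⇐ macrocyclic chlorohydrin diol 38; the γ-lactone is closed last by oxidative lactonisation.
2. 38 ⇐ allyl bromide/lactol 37 by a Cr-catalysed intramolecular γ-chloroallylation that forms C6–C7, the ten-membered ring, C6–Cl and C7–O in one step.
3. 37 ⇐ core 11 + chloroenal 16 + iodoalkene 28 by two Ni/Cr-catalysed alkenyl iodide–aldehyde couplings (C3–C4, then C8–C9); C8 comes from a directed epoxidation followed by acetate-assisted inversion.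
4. 11 ⇐ catalytic asymmetric Diels–Alder of enal 3 with siloxydiene 5, then Saegusa oxidation, Takai olefination and enolate acetoxylation.
5. Ring order: cyclohexenone (step 4) → ten-membered carbocycle (step 27) → γ-lactone (step 28).

Assumption: briarane numbering (C1–C20) is used for all intermediates, and fragment 16 is carried as the single (Z)-isomer obtained by separating the mono-desilylation isomers in step 10 (the other isomer is re-silylated to 14).

**Route**

Step 1
Reactants: 1 3-methylbut-2-en-1-ol (prenol)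
Product: 2 prenyl 4-methoxybenzyl ether
Conditions: NaH, PMBCl, Bu4NI (cat.), THF, 0 °C → rt
Reagents that add atoms: 4-methoxybenzyl chloride, COc1ccc(CCl)cc1
Why: Williamson etherification masks the future C9 oxygen as a PMB ether that survives the Lewis acid, strong base and Cr(II) steps that follow.

Step 2
Reactants: 2 prenyl 4-methoxybenzyl ether
Product: 3 (E)-4-[(4-methoxybenzyl)oxy]-2-methylbut-2-enal
Conditions: SeO2 (1.2 equiv), pyridine (cat.), 1,4-dioxane, 80 °C
Reagents that add atoms: selenium dioxide, O=[Se]=O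
Why: Riley allylic oxidation (ene then [2,3] shift) attacks the (E)-methyl group of the trisubstituted alkene and gives the (E)-enal directly.

Step 3
Reactants: 4 pent-1-en-3-one
Product: 5 (Z)-triisopropyl(penta-1,3-dien-3-yloxy)silane
Conditions: TIPSOTf, Et3N, Et2O, 0 °C
Reagents that add atoms: triisopropylsilyl triflate, CC(C)[Si](C(C)C)(C(C)C)OS(=O)(=O)C(F)(F)F
Why: Soft enolisation and O-silylation of the ethyl ketone give the (Z)-2-siloxydiene, with the methyl group outside the s-cis diene.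

Step 4
Reactants: 3 (E)-4-[(4-methoxybenzyl)oxy]-2-methylbut-2-enal + 5 (Z)-triisopropyl(penta-1,3-dien-3-yloxy)silane
Product: 6 (1S,5S,6S)-6-{[(4-methoxybenzyl)oxy]methyl}-1,5-dimethyl-4-[(triisopropylsilyl)oxy]cyclohex-3-ene-1-carbaldehyde
Conditions: (R)-o-tolyl-CBS-oxazaborolidinium triflimide (20 mol %), CH2Cl2, −78 → −40 °C
Reagents that add atoms: none
Why: Catalytic asymmetric Diels–Alder reaction (Corey oxazaborolidinium) in which the siloxy carbon ends para to the formyl-bearing C1, the (E)-enal geometry places Me-15 cis to C9, and the catalyst-exposed face of the s-trans enal sets C1 and C10 (antipodal catalyst if the opposite sense is found); the C11 epimers converge in step 7.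

Step 5
Reactants: 6 Diels–Alder adduct (TIPS enol ether)
Product: 7 (1S,5S,6S)-6-{[(4-methoxybenzyl)oxy]methyl}-1,5-dimethyl-4-oxocyclohex-2-ene-1-carbaldehyde
Conditions: Pd(OAc)2 (1.1 equiv), MeCN, rt
Reagents that add atoms: none
Why: Saegusa–Ito oxidation turns the regiodefined silyl enol ether into the C13=C14 enone without touching the non-enolisable aldehyde.

Step 6
Reactants: 7 enone aldehyde
Product: 8 (4S,5S,6S)-4-[(E)-2-iodoethenyl]-5-{[(4-methoxybenzyl)oxy]methyl}-4,6-dimethylcyclohex-2-en-1-one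
Conditions: CrCl2 (6 equiv), CHI3 (2 equiv), THF/1,4-dioxane 1:6, 0 °C → rt
Reagents that add atoms: iodoform, IC(I)I
Why: Takai olefination is aldehyde-selective in the presence of the ketone and gives the (E)-alkenyl iodide (C2=C3) even from a neopentyl aldehyde.

Step 7
Reactants: 8 (E)-iodoethenyl cyclohexenone
Product: 11 (1S,5S,6S)-5-[(E)-2-iodoethenyl]-6-{[(4-methoxybenzyl)oxy]methyl}-1,5-dimethyl-2-oxocyclohex-3-en-1-yl acetate, via potassium dienolate 9 (not isolated), via potassium alkoxide 10 (not isolated)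
Conditions: KHMDS (1.1 equiv), THF, −78 °C; Davis oxaziridine (1.3 equiv); then Ac2O (3 equiv), −78 → 0 °C
Reagents that add atoms: 2-(phenylsulfonyl)-3-phenyloxaziridine, O=S(=O)(c1ccccc1)N1OC1c1ccccc1; acetic anhydride, CC(=O)OC(C)=O
Why: Davis enolate hydroxylation of the only possible (C11) enolate occurs anti to the pseudo-axial C10 substituent, which sets C11, and the tertiary alkoxide is acetylated in the same flask.

Step 8
Reactants: 12 1,3-dihydroxypropan-2-one (used as its dimer)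
Product: 13 1,3-bis[(triethylsilyl)oxy]propan-2-one
Conditions: TESCl (2.2 equiv), imidazole, DMF, 0 °C
Reagents that add atoms: chlorotriethylsilane, CC[Si](Cl)(CC)CC
Why: Standard silylation gives a symmetric ketone, so the following olefination has no E/Z issue.

Step 9
Reactants: 13 1,3-bis[(triethylsilyl)oxy]propan-2-one
Product: 14 [2-(chloromethylidene)propane-1,3-diyl]bis(oxy)bis(triethylsilane)
Conditions: Ph3P(CH2Cl)Cl, NaHMDS, THF, −78 °C; then 13, −78 → 0 °C
Reagents that add atoms: (chloromethyl)triphenylphosphonium chloride, ClC[P+](c1ccccc1)(c1ccccc1)c1ccccc1.[Cl-]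
Why: Wittig chloromethylenation of the symmetric ketone installs C6 with its chlorine as a vinyl chloride.

Step 10
Reactants: 14 bis-TES vinyl chloride
Product: 15 (E)-3-chloro-2-{[(triethylsilyl)oxy]methyl}prop-2-en-1-ol
Conditions: HF·pyridine (1.0 equiv), pyridine, THF, −10 °C; chromatography (other isomer and diol re-silylated to 14)
Reagents that add atoms: none
Why: Statistical mono-desilylation gives the two geometric mono-alcohols, and the one with the free CH2OH cis to Cl is isolated.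

Step 11
Reactants: 15 mono-alcohol
Product: 16 (Z)-3-chloro-2-{[(triethylsilyl)oxy]methyl}prop-2-enal
Conditions: MnO2, CH2Cl2, rt
Reagents that add atoms: none
Why: MnO2 oxidation of the allylic alcohol gives the C4 aldehyde with Cl cis to CHO, without acid or base that could cleave the TES ether.

Step 12
Reactants: 11 alkenyl iodide acetate + 16 (Z)-chloroenal
Product: 17 (1S,5S,6S)-5-[(1E,3S,4Z)-5-chloro-3-[(triethylsilyl)oxy]-4-{[(triethylsilyl)oxy]methyl}penta-1,4-dien-1-yl]-6-{[(4-methoxybenzyl)oxy]methyl}-1,5-dimethyl-2-oxocyclohex-3-en-1-yl acetate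
Conditions: CrCl2 (10 mol %), Kishi-type chiral sulfonamide–oxazoline ligand (11 mol %, enantiomer for Si-face addition), proton sponge, NiCl2·(2,9-dimethylphenanthroline) (2 mol %), Mn, TESCl, LiCl, MeCN, rt
Reagents that add atoms: chlorotriethylsilane, CC[Si](Cl)(CC)CC
Why: Catalytic asymmetric Nozaki–Hiyama–Kishi coupling forms C3–C4 chemoselectively at the aldehyde, the ligand controls the new C4 carbinol (4S), and TESCl turnover delivers it as the silyl ether.

Step 13
Reactants: 17 C9 PMB ether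
Product: 18 C9 primary alcohol (6-hydroxymethyl analogue of 17)
Conditions: DDQ, CH2Cl2/pH 7 buffer, 0 °C
Reagents that add atoms: none
Why: Oxidative PMB cleavage is orthogonal to the TES ethers, the acetate and the vinyl chloride.

Step 14
Reactants: 18 C9 primary alcohol
Product: 19 C9 aldehyde (6-formyl analogue of 17; ring centres 1S,5S,6R)
Conditions: Dess–Martin periodinane, NaHCO3, CH2Cl2, 0 °C; used at once
Reagents that add atoms: none
Why: Buffered Dess–Martin oxidation gives the β-acetoxy aldehyde without epimerising C10 or eliminating the C11 acetate.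

Step 15
Reactants: 20 methyl (S)-3-hydroxy-2-methylpropanoate
Product: 21 methyl (S)-2-methyl-3-[(triethylsilyl)oxy]propanoate
Conditions: TESCl, imidazole, CH2Cl2, 0 °C
Reagents that add atoms: chlorotriethylsilane, CC[Si](Cl)(CC)CC
Why: Silylation protects the future C19 oxygen; the chiral-pool stereocentre becomes C17.

Step 16
Reactants: 21 silylated Roche ester
Product: 23 (S)-2-methyl-3-[(triethylsilyl)oxy]propanal, via aluminium hemiacetal 22 (not isolated)
Conditions: DIBAL-H (1.1 equiv), CH2Cl2, −78 °C; Rochelle salt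
Reagents that add atoms: none
Why: Low-temperature DIBAL-H reduction stops at the tetrahedral aluminium hemiacetal, which releases the aldehyde on work-up without racemisation.

Step 17
Reactants: 23 aldehyde
Product: 24 (R)-[(4,4-dibromo-2-methylbut-3-en-1-yl)oxy]triethylsilane
Conditions: CBr4, PPh3, 2,6-lutidine, CH2Cl2, 0 °C
Reagents that add atoms: carbon tetrabromide, BrC(Br)(Br)Br
Why: Ramirez dibromo-olefination (first stage of Corey–Fuchs) adds the future C7 carbon under non-basic conditions.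

Step 18
Reactants: 24 dibromoalkene
Product: 26 (R)-triethyl[(2-methylbut-3-yn-1-yl)oxy]silane, via lithium acetylide 25 (not isolated)
Conditions: n-BuLi (2.1 equiv), THF, −78 °C; aq. NH4Cl
Reagents that add atoms: none
Why: Corey–Fuchs Br/Li exchange and Fritsch–Buttenberg–Wiechell rearrangement give the terminal alkyne and avoid methanolic base, which would attack the TES ether.

Step 19
Reactants: 26 terminal alkyne
Product: 28 (S)-triethyl[(3-iodo-2-methylbut-3-en-1-yl)oxy]silane, via alkenylalane 27 (not isolated)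
Conditions: Ni(dppp)Cl2 (3 mol %), DIBAL-H, THF, 0 °C → rt; then I2, −78 → 0 °C
Reagents that add atoms: iodine, II
Why: Ni-catalysed α-selective hydroalumination followed by iodinolysis gives the 2-iodo-1-alkene (Markovnikov) in which C8 carries the iodine.

Step 20
Reactants: 19 C9 aldehyde + 28 2-iodoalkene
Product: 29 (9S)-allylic alcohol (C9 carbinol bearing C8(=C7H2)–C17H(CH3)–C19H2OTES)
Conditions: CrCl2 (10 mol %), chiral sulfonamide–oxazoline ligand (11 mol %, enantiomer for Re-face addition), proton sponge, NiCl2·(2,9-dimethylphenanthroline) (2 mol %), Mn, Cp2ZrCl2, LiCl, MeCN, rt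
Reagents that add atoms: none
Why: Catalyst-controlled Nozaki–Hiyama–Kishi coupling forms C8–C9 at the aldehyde only (enone, acetate and vinyl chloride are inert) and sets C9 (S) by ligand-directed Re-face addition.

Step 21
Reactants: 29 (9S)-allylic alcohol
Product: 30 8,9-anti epoxy alcohol (C7–C8 epoxide)
Conditions: VO(acac)2 (5 mol %), t-BuOOH, CH2Cl2, 0 °C
Reagents that add atoms: tert-butyl hydroperoxide, CC(C)(C)OO
Why: Hydroxyl-directed vanadium epoxidation touches only the allylic-alcohol alkene and, with a geminally substituted (A1,2-strained) alkene, gives the erythro (8,9-anti) epoxy alcohol.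

Step 22
Reactants: 30 epoxy alcohol
Product: 31 epoxy acetate (9-O-acetyl-30)
Conditions: Ac2O, pyridine, DMAP (cat.), CH2Cl2, 0 °C → rt
Reagents that add atoms: acetic anhydride, CC(=O)OC(C)=O
Why: Acetylation installs the C9 acetate of the target, which also serves as the internal nucleophile in the next step.

Step 23
Reactants: 31 epoxy acetate
Product: 33 8,9-syn 7,8-diol 9-acetate, via dioxolanylium ion 32 (not isolated)
Conditions: BF3·OEt2 (1.1 equiv), CH2Cl2, −78 °C; then H2O/THF, NaHCO3, 0 °C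
Reagents that add atoms: water, O
Why: Lewis-acid epoxide opening with anchimeric assistance: the acetate carbonyl attacks the tertiary C8 in a 5-exo mode with inversion (8,9-anti becomes 8,9-syn), and hydrolysis of the dioxolanylium ion expels the more basic tertiary oxygen, leaving C8–OH, C9–OAc and a primary C7–OH.

Step 24
Reactants: 33 diol acetate
Product: 34 C7 aldehyde (α-hydroxy aldehyde)
Conditions: TEMPO (10 mol %), NCS, Bu4NCl (cat.), CH2Cl2/aq. NaHCO3–K2CO3 (pH 8.6), rt; run directly after step 23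
Reagents that add atoms: none
Why: Oxoammonium (TEMPO/NCS) oxidation takes the primary C7–OH to the aldehyde without glycol cleavage and removes the primary hydroxyl before acyl migration can occur.

Step 25
Reactants: 34 C7 aldehyde
Product: 36 lactol (C7 hemiacetal with O-19; free C16–OH), via dihydroxy aldehyde 35 (not isolated)
Conditions: HF·pyridine, pyridine, THF, 0 °C
Reagents that add atoms: none
Why: Buffered HF cleaves the two primary TES ethers faster than the secondary bis-allylic one at C4, and the freed C19–OH closes onto the C7 aldehyde as a five-membered lactol.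

Step 26
Reactants: 36 lactol
Product: 37 allylic bromide lactol
Conditions: CBr4, PPh3, 2,6-lutidine, CH2Cl2, −40 → −10 °C
Reagents that add atoms: carbon tetrabromide, BrC(Br)(Br)Br
Why: Appel bromination converts the primary allylic C16–OH much faster than the hemiacetal or the tertiary hydroxyl.

Step 27
Reactants: 37 allylic bromide lactol
Product: 38 macrocyclic chlorohydrin diol (ten-membered ring; 6S,7R)
Conditions: CrCl2 (20 mol %), chiral sulfonamide–oxazoline ligand (22 mol %), proton sponge, Mn (3 equiv), Cp2ZrCl2 (1.5 equiv), LiCl, MeCN/THF 3:1, syringe-pump addition to 2 mM, rt; aq. potassium serinate work-up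
Reagents that add atoms: none
Why: Proposed new method: a Cr-catalysed, ligand-controlled intramolecular Nozaki–Hiyama γ-chloroallylation, in which Cr(II) (regenerated by Mn) inserts into the allylic C–Br bond to give an (E)-γ-chloroallyl-Cr(III) species (Cl trans to CH2Cr) that adds through a closed six-membered chair transition state to the ring-opened lactol aldehyde, forming C6–C7, the ten-membered ring, the exocyclic methylene and the anti-chlorohydrin, while the chiral ligand selects the Si face of the C7 aldehyde (7R, hence 6S) and Cp2ZrCl2 releases the alkoxide; the closest known reactions are Cr-catalysed asymmetric allylation/crotylation, the Cr-mediated addition of 1,3-dichloropropene to aldehydes and stoichiometric Cr-mediated macrocyclic allylations.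

Step 28
Reactants: 38 macrocyclic diol
Product: 41 4-O-TES lactone, via C19 aldehyde 39 (not isolated), via lactol 40 (not isolated)
Conditions: TEMPO (20 mol %), PhI(OAc)2 (2.5 equiv), CH2Cl2, rt
Reagents that add atoms: none
Why: TEMPO/PhI(OAc)2 oxidative lactonisation oxidises only the primary C19–OH, the aldehyde is trapped by C7–OH, and the lactol is oxidised to the γ-lactone under non-basic conditions that spare the chlorohydrin.

Step 29
Reactants: 41 4-O-TES lactone
Product: 42 CNP0196166.1 (target)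
Conditions: HF·pyridine, pyridine, THF, 0 °C → rt
Reagents that add atoms: none
Why: Buffered fluoride desilylation frees the bis-allylic C4–OH without ionising it or disturbing the allylic chloride, acetates or β-hydroxy lactone.

**Compound list**

1 | 3-methylbut-2-en-1-ol (prenol) | CC(C)=CCO | starting material
2 | 1-methoxy-4-{[(3-methylbut-2-en-1-yl)oxy]methyl}benzene | CC(C)=CCOCc1ccc(OC)cc1 | intermediate
3 | (E)-4-[(4-methoxybenzyl)oxy]-2-methylbut-2-enal | O=C/C(C)=C/COCc1ccc(OC)cc1 | intermediate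
4 | pent-1-en-3-one | CCC(=O)C=C | starting material
5 | (Z)-triisopropyl(penta-1,3-dien-3-yloxy)silane | C/C=C(/C=C)O[Si](C(C)C)(C(C)C)C(C)C | intermediate
6 | (1S,5S,6S)-6-{[(4-methoxybenzyl)oxy]methyl}-1,5-dimethyl-4-[(triisopropylsilyl)oxy]cyclohex-3-ene-1-carbaldehyde (major C5 epimer drawn) | O=C[C@@]1(C)CC=C(O[Si](C(C)C)(C(C)C)C(C)C)[C@@H](C)[C@@H]1COCc2ccc(OC)cc2 | intermediate
7 | (1S,5S,6S)-6-{[(4-methoxybenzyl)oxy]methyl}-1,5-dimethyl-4-oxocyclohex-2-ene-1-carbaldehyde | O=C[C@@]1(C)C=CC(=O)[C@@H](C)[C@@H]1COCc2ccc(OC)cc2 | intermediate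
8 | (4S,5S,6S)-4-[(E)-2-iodoethenyl]-5-{[(4-methoxybenzyl)oxy]methyl}-4,6-dimethylcyclohex-2-en-1-one | I/C=C/[C@@]1(C)C=CC(=O)[C@@H](C)[C@@H]1COCc2ccc(OC)cc2 | intermediate
9 | potassium dienolate of 8 (C11=C12–O−) | I/C=C/[C@@]1(C)C=CC([O-])=C(C)[C@@H]1COCc2ccc(OC)cc2.[K+] | intermediate
10 | potassium alkoxide of the C11 tertiary α-ketol (C11 configured as in 11) | I/C=C/[C@@]1(C)C=CC(=O)[C@@](C)([O-])[C@@H]1COCc2ccc(OC)cc2.[K+] | intermediate
11 | (1S,5S,6S)-5-[(E)-2-iodoethenyl]-6-{[(4-methoxybenzyl)oxy]methyl}-1,5-dimethyl-2-oxocyclohex-3-en-1-yl acetate | I/C=C/[C@@]1(C)C=CC(=O)[C@@](C)(OC(C)=O)[C@@H]1COCc2ccc(OC)cc2 | intermediate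
12 | 1,3-dihydroxypropan-2-one | OCC(=O)CO | starting material
13 | 1,3-bis[(triethylsilyl)oxy]propan-2-one | CC[Si](CC)(CC)OCC(=O)CO[Si](CC)(CC)CC | intermediate
14 | [2-(chloromethylidene)propane-1,3-diyl]bis(oxy)bis(triethylsilane) | ClC=C(CO[Si](CC)(CC)CC)CO[Si](CC)(CC)CC | intermediate
15 | (E)-3-chloro-2-{[(triethylsilyl)oxy]methyl}prop-2-en-1-ol (CH2OH cis to Cl) | Cl/C=C(\CO)CO[Si](CC)(CC)CC | intermediate
16 | (Z)-3-chloro-2-{[(triethylsilyl)oxy]methyl}prop-2-enal (CHO cis to Cl) | Cl/C=C(\C=O)CO[Si](CC)(CC)CC | intermediate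
17 | (1S,5S,6S)-5-[(1E,3S,4Z)-5-chloro-3-[(triethylsilyl)oxy]-4-{[(triethylsilyl)oxy]methyl}penta-1,4-dien-1-yl]-6-{[(4-methoxybenzyl)oxy]methyl}-1,5-dimethyl-2-oxocyclohex-3-en-1-yl acetate | Cl/C=C(CO[Si](CC)(CC)CC)\[C@@H](O[Si](CC)(CC)CC)/C=C/[C@@]1(C)C=CC(=O)[C@@](C)(OC(C)=O)[C@@H]1COCc2ccc(OC)cc2 | intermediate
18 | 6-(hydroxymethyl) analogue of 17 (C9–OH; 1S,5S,6S) | Cl/C=C(CO[Si](CC)(CC)CC)\[C@@H](O[Si](CC)(CC)CC)/C=C/[C@@]1(C)C=CC(=O)[C@@](C)(OC(C)=O)[C@@H]1CO | intermediate
19 | 6-formyl analogue of 17 (C9 aldehyde; 1S,5S,6R) | Cl/C=C(CO[Si](CC)(CC)CC)\[C@@H](O[Si](CC)(CC)CC)/C=C/[C@@]1(C)C=CC(=O)[C@@](C)(OC(C)=O)[C@@H]1C=O | intermediate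
20 | methyl (S)-3-hydroxy-2-methylpropanoate | COC(=O)[C@@H](C)CO | starting material
21 | methyl (S)-2-methyl-3-[(triethylsilyl)oxy]propanoate | COC(=O)[C@@H](C)CO[Si](CC)(CC)CC | intermediate
22 | diisobutylaluminium hemiacetal of 21 (hemiacetal carbon unassigned) | COC(O[Al](CC(C)C)CC(C)C)[C@@H](C)CO[Si](CC)(CC)CC | intermediate
23 | (S)-2-methyl-3-[(triethylsilyl)oxy]propanal | O=C[C@@H](C)CO[Si](CC)(CC)CC | intermediate
24 | (R)-[(4,4-dibromo-2-methylbut-3-en-1-yl)oxy]triethylsilane | BrC(Br)=C[C@@H](C)CO[Si](CC)(CC)CC | intermediate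
25 | lithium acetylide of 26 | [Li]C#C[C@@H](C)CO[Si](CC)(CC)CC | intermediate
26 | (R)-triethyl[(2-methylbut-3-yn-1-yl)oxy]silane | C#C[C@@H](C)CO[Si](CC)(CC)CC | intermediate
27 | diisobutyl[(3-methyl-4-(triethylsilyloxy)but-1-en-2-yl)]alane (C17 configured as in 28) | C=C([Al](CC(C)C)CC(C)C)[C@@H](C)CO[Si](CC)(CC)CC | intermediate
28 | (S)-triethyl[(3-iodo-2-methylbut-3-en-1-yl)oxy]silane | C=C(I)[C@@H](C)CO[Si](CC)(CC)CC | intermediate
29 | (9S)-allylic alcohol: 19 with the formyl carbon converted into CH(OH) bearing C8(=CH2)–CH(CH3)–CH2OTES (C17 from 28) | Cl/C=C(CO[Si](CC)(CC)CC)\[C@@H](O[Si](CC)(CC)CC)/C=C/[C@@]1(C)C=CC(=O)[C@@](C)(OC(C)=O)[C@@H]1[C@H](O)C(=C)[C@@H](C)CO[Si](CC)(CC)CC | intermediate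
30 | 8,9-anti epoxy alcohol: 29 with the C8=C7 alkene epoxidised, C8–O anti to C9–OH in the C10–C9–C8–C7 zigzag | Cl/C=C(CO[Si](CC)(CC)CC)\[C@@H](O[Si](CC)(CC)CC)/C=C/[C@@]1(C)C=CC(=O)[C@@](C)(OC(C)=O)[C@@H]1[C@H](O)[C@@]3(OC3)[C@@H](C)CO[Si](CC)(CC)CC | intermediate
31 | 9-O-acetate of 30 | Cl/C=C(CO[Si](CC)(CC)CC)\[C@@H](O[Si](CC)(CC)CC)/C=C/[C@@]1(C)C=CC(=O)[C@@](C)(OC(C)=O)[C@@H]1[C@H](OC(C)=O)[C@@]3(OC3)[C@@H](C)CO[Si](CC)(CC)CC | intermediate
32 | 2-methyl-1,3-dioxolan-2-ylium spanning O-8/O-9 (C8 inverted) with C7–O–BF3− | Cl/C=C(CO[Si](CC)(CC)CC)\[C@@H](O[Si](CC)(CC)CC)/C=C/[C@@]1(C)C=CC(=O)[C@@](C)(OC(C)=O)[C@@H]1[C@@H]3OC(C)=[O+][C@]3(CO[B-](F)(F)F)[C@@H](C)CO[Si](CC)(CC)CC | intermediate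
33 | 8,9-syn diol acetate: C7H2OH, C8–OH (configured as in the target), C9–OAc | Cl/C=C(CO[Si](CC)(CC)CC)\[C@@H](O[Si](CC)(CC)CC)/C=C/[C@@]1(C)C=CC(=O)[C@@](C)(OC(C)=O)[C@@H]1[C@H](OC(C)=O)[C@](CO)(O)[C@@H](C)CO[Si](CC)(CC)CC | intermediate
34 | C7 aldehyde of 33 (α-hydroxy aldehyde) | Cl/C=C(CO[Si](CC)(CC)CC)\[C@@H](O[Si](CC)(CC)CC)/C=C/[C@@]1(C)C=CC(=O)[C@@](C)(OC(C)=O)[C@@H]1[C@H](OC(C)=O)[C@](C=O)(O)[C@@H](C)CO[Si](CC)(CC)CC | intermediate
35 | 16,19-dihydroxy C7 aldehyde (4-O-TES retained) | Cl/C=C(CO)\[C@@H](O[Si](CC)(CC)CC)/C=C/[C@@]1(C)C=CC(=O)[C@@](C)(OC(C)=O)[C@@H]1[C@H](OC(C)=O)[C@](C=O)(O)[C@@H](C)CO | intermediate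
36 | lactol: five-membered C7 hemiacetal with O-19 (anomer mixture), free C16–OH | Cl/C=C(CO)\[C@@H](O[Si](CC)(CC)CC)/C=C/[C@@]1(C)C=CC(=O)[C@@](C)(OC(C)=O)[C@@H]1[C@H](OC(C)=O)[C@]3(O)[C@@H](C)COC3O | intermediate
37 | allylic bromide lactol (C16–Br; Cl trans to CH2Br) | Cl/C=C(CBr)\[C@@H](O[Si](CC)(CC)CC)/C=C/[C@@]1(C)C=CC(=O)[C@@](C)(OC(C)=O)[C@@H]1[C@H](OC(C)=O)[C@]3(O)[C@@H](C)COC3O | intermediate
38 | macrocyclic chlorohydrin diol: ten-membered ring, 6S-Cl, 7R-OH, C19H2OH, 4-O-TES | C=C1[C@@H](O[Si](CC)(CC)CC)/C=C/[C@@]2(C)C=CC(=O)[C@@](C)(OC(C)=O)[C@@H]2[C@H](OC(C)=O)[C@](O)([C@@H](C)CO)[C@@H](O)[C@H]1Cl | intermediate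
39 | C19 aldehyde of 38 | C=C1[C@@H](O[Si](CC)(CC)CC)/C=C/[C@@]2(C)C=CC(=O)[C@@](C)(OC(C)=O)[C@@H]2[C@H](OC(C)=O)[C@](O)([C@@H](C)C=O)[C@@H](O)[C@H]1Cl | intermediate
40 | C19 lactol (O-7 to C19; anomer mixture) | C=C1[C@@H](O[Si](CC)(CC)CC)/C=C/[C@@]2(C)C=CC(=O)[C@@](C)(OC(C)=O)[C@@H]2[C@H](OC(C)=O)[C@]2(O)[C@@H](C)C(O)O[C@H]2[C@H]1Cl | intermediate
41 | 4-O-triethylsilyl ether of the target | C=C1[C@@H](O[Si](CC)(CC)CC)/C=C/[C@@]2(C)C=CC(=O)[C@@](C)(OC(C)=O)[C@@H]2[C@H](OC(C)=O)[C@]2(O)[C@@H](C)C(=O)O[C@H]2[C@H]1Cl | intermediate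
42 | CNP0196166.1 (1S,4S,6S,7R,8R,9S,10S,11S,17R; 2E) | C=C1[C@@H](O)/C=C/[C@@]2(C)C=CC(=O)[C@@](C)(OC(C)=O)[C@@H]2[C@H](OC(C)=O)[C@]2(O)[C@@H](C)C(=O)O[C@H]2[C@H]1Cl | target

**Totals and risks**

Total step count: 29. Longest linear sequence: 19 steps (1 → 2 → 3 → 6 → 7 → 8 → 11 → 17 → 18 → 19 → 29 → 30 → 31 → 33 → 34 → 36 → 37 → 38 → 41 → 42).

Most likely to fail, step 27 (the new Cr-catalysed macrocyclising γ-chloroallylation): ring strain, protonation of the allylchromium by the free hydroxyls, or poor face selectivity at C7 could defeat it. The fallback sets out from 37 and returns at 38. Pd-catalysed borylation of the allylic bromide (Pd2(dba)3, B2pin2, THF) gives the γ-chloroallyl pinacol boronate F1. Heating F1 at high dilution (toluene, 60 °C) closes the ring by intramolecular allylboration through the chair transition state known for γ-chloroallylboron reagents (anti-chlorohydrin), and triethanolamine work-up gives 38.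

Second, step 4 (enantioselective Diels–Alder of a trisubstituted enal): the dienophile is hindered and the catalyst may give low conversion or ee. The fallback sets out from 3 and returns at 7. Butan-2-one and DMF dimethyl acetal give (E)-1-(dimethylamino)pent-1-en-3-one F2. KHMDS/TBSCl converts it into the aminosiloxydiene F3, which is far more reactive than 5. Its cycloaddition with 3 under Jacobsen's (salen)Cr(III) catalysis gives the amino silyl enol ether cycloadduct F4, and HF in MeCN removes the silyl group and eliminates dimethylamine to give enone aldehyde 7 directly.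

Third, step 23 (acetate-assisted epoxide opening with inversion at the tertiary C8): Meinwald rearrangement of the 2,2-disubstituted epoxide or acetate scrambling to O-7/O-8 are the dangers. The fallback sets out from 30 and returns at 34. Boc2O/DMAP gives the tert-butyl carbonate F5. BF3·OEt2 then gives the 8,9-cyclic carbonate F6 (carbonate-terminated epoxide opening, inversion at C8, no acyl ambiguity). K2CO3/MeOH at 0 °C gives triol F7, TEMPO/NCS oxidation gives hydroxy aldehyde F8, and selective acetylation of the secondary C9–OH (Ac2O, pyridine) gives 34.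

Further compounds
F1 | step 27 | γ-chloroallyl pinacol boronate (C16–Bpin analogue of 37) | Cl/C=C(CB2OC(C)(C)C(C)(C)O2)\[C@@H](O[Si](CC)(CC)CC)/C=C/[C@@]1(C)C=CC(=O)[C@@](C)(OC(C)=O)[C@@H]1[C@H](OC(C)=O)[C@]3(O)[C@@H](C)COC3O
F2 | step 4 | (E)-1-(dimethylamino)pent-1-en-3-one | CCC(=O)/C=C/N(C)C
F3 | step 4 | (1E,3Z)-3-[(tert-butyldimethylsilyl)oxy]-N,N-dimethylpenta-1,3-dien-1-amine | C/C=C(O[Si](C)(C)C(C)(C)C)/C=C/N(C)C
F4 | step 4 | amino silyl enol ether cycloadduct (NMe2 at C14 cis to CHO) | O=C[C@@]1(C)[C@@H](N(C)C)C=C(O[Si](C)(C)C(C)(C)C)[C@@H](C)[C@@H]1COCc2ccc(OC)cc2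
F5 | step 23 | 9-O-tert-butoxycarbonyl derivative of 30 | Cl/C=C(CO[Si](CC)(CC)CC)\[C@@H](O[Si](CC)(CC)CC)/C=C/[C@@]1(C)C=CC(=O)[C@@](C)(OC(C)=O)[C@@H]1[C@H](OC(=O)OC(C)(C)C)[C@@]3(OC3)[C@@H](C)CO[Si](CC)(CC)CC
F6 | step 23 | 8,9-cyclic carbonate with free C7H2OH (C8 inverted) | Cl/C=C(CO[Si](CC)(CC)CC)\[C@@H](O[Si](CC)(CC)CC)/C=C/[C@@]1(C)C=CC(=O)[C@@](C)(OC(C)=O)[C@@H]1[C@@H]3OC(=O)O[C@]3(CO)[C@@H](C)CO[Si](CC)(CC)CC
F7 | step 23 | 7,8,9-triol (8,9-syn) | Cl/C=C(CO[Si](CC)(CC)CC)\[C@@H](O[Si](CC)(CC)CC)/C=C/[C@@]1(C)C=CC(=O)[C@@](C)(OC(C)=O)[C@@H]1[C@H](O)[C@](CO)(O)[C@@H](C)CO[Si](CC)(CC)CC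
F8 | step 23 | 8,9-dihydroxy C7 aldehyde | Cl/C=C(CO[Si](CC)(CC)CC)\[C@@H](O[Si](CC)(CC)CC)/C=C/[C@@]1(C)C=CC(=O)[C@@](C)(OC(C)=O)[C@@H]1[C@H](O)[C@](C=O)(O)[C@@H](C)CO[Si](CC)(CC)CC
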